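The ten-membered ring is made by cutting a bond, not by closing one. In the target the E C1=C10 alkene and the oxygenated C5 are 1,3-related through C10, so the germacrane ring maps onto a trans-fused decalin (ring A: C1–C5 and C10; ring B: C5–C10) whose shared C5–C10 bond is sacrificial. A Wharton fragmentation of the C5 alkoxide against an equatorial C1 mesylate breaks this bond and, in one operation, forms the C5 ketone, the E alkene and the cyclodecene. The precursor 25 is a 5α-hydroxy-1β-mesyloxy trans-decalin that already holds C14, C15, the C9 oxygen and the C7 side chain with correct configuration.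

Key step: step 22

Remarks on the chemistry:
- Numbering is germacrane numbering throughout (ring C1–C10, C11–C13 on C7, C14 on C10, C15 on C4). In the decalins β is the face of the C10–C14 bond. TBS = tert-butyldimethylsilyl, TES = triethylsilyl, TIPS = triisopropylsilyl, PMB = 4-methoxybenzyl.
- Stereochemical check of 25: C14 (β) and the C5 hydroxyl (α) are trans-diaxial, the C1 mesylate, the C9 ether and the C7 side chain are equatorial (β); this matches 4S,5R,7R,9S in the target and needs no correction.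
- Design of the precursor: the more robust TIPS ether sits on C15, which is unmasked last, and the more labile TBS ether on C12, which is unmasked first, so no protecting-group exchange is needed after the key step. C1 is reduced before ring B is closed, which leaves C4 as the only enolisable position for placing C15.
- Assumption: C4 is drawn as the equatorial (4α) epimer from step 17 on; either epimer serves, because step 23 makes C4 an alkene carbon.

Step 1
Reactants: 1 2-bromoprop-2-en-1-ol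
Product: 2 tert-butyl[(2-bromoprop-2-en-1-yl)oxy]dimethylsilane
Conditions: TBSCl, imidazole, CH2Cl2, 0 °C to rt
Reagents that add atoms: tert-butyldimethylsilyl chloride, CC(C)(C)[Si](C)(C)Cl
Why: Silylation of a primary allylic alcohol through the N-silylimidazolium ion masks O12 as an ether that withstands the later base, hydride and samarium steps.

Step 2
Reactants: 2 tert-butyl[(2-bromoprop-2-en-1-yl)oxy]dimethylsilane
Product: 3 2-[3-(TBS-oxy)prop-1-en-2-yl]-4,4,5,5-tetramethyl-1,3,2-dioxaborolane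
Conditions: B2pin2, PdCl2(PPh3)2 (3 mol %), PPh3, KOPh, toluene, 50 °C
Reagents that add atoms: bis(pinacolato)diboron, CC1(C)OB(OC1(C)C)B1OC(C)(C)C(C)(C)O1
Why: Miyaura borylation of a 1-bromoalkene (oxidative addition to zerovalent palladium, phenoxide-assisted boryl transfer, reductive elimination) gives the alkenylboronate without touching the allylic silyl ether.

Step 3
Reactants: 3 2-[3-(TBS-oxy)prop-1-en-2-yl]-4,4,5,5-tetramethyl-1,3,2-dioxaborolane; 4 furan-2(5H)-one
Product: 5 (S)-4-[3-(TBS-oxy)prop-1-en-2-yl]dihydrofuran-2(3H)-one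
Conditions: [Rh(OH)(cod)]2 (2.5 mol %), (S)-BINAP (6 mol %), KOH (0.2 equiv), dioxane/H2O 10:1, 50 °C; acidic work-up
Reagents that add atoms: none
Why: Rhodium-catalysed asymmetric conjugate addition (Hayashi–Miyaura reaction): the alkenyl group passes from boron to rhodium, adds across the butenolide C=C and the rhodium enolate is protonated by water, the (S)-BINAP complex shielding the same enone face as in additions to cyclohexenone so that C7 should form S.

Step 4
Reactants: 5 (S)-4-[3-(TBS-oxy)prop-1-en-2-yl]dihydrofuran-2(3H)-one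
Product: 6 (3S)-4-hydroxy-N-methoxy-N-methyl-3-[3-(TBS-oxy)prop-1-en-2-yl]butanamide
Conditions: MeNH(OMe)·HCl, AlMe3, CH2Cl2, 0 °C to rt
Reagents that add atoms: N,O-dimethylhydroxylamine hydrochloride, CNOC.Cl
Why: Weinreb aminolysis of the lactone by the aluminium amide opens the ring to the C6 primary alcohol and a C9 acyl group that can later be reduced to the aldehyde without over-reduction.

Step 5
Reactants: 6 (3S)-4-hydroxy-N-methoxy-N-methyl-3-[3-(TBS-oxy)prop-1-en-2-yl]butanamide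
Product: 7 (3S)-N-methoxy-N-methyl-3-[3-(TBS-oxy)prop-1-en-2-yl]-4-(TES-oxy)butanamide
Conditions: TESCl, imidazole, CH2Cl2, 0 °C
Reagents that add atoms: triethylsilyl chloride, CC[Si](Cl)(CC)CC
Why: Silylation of the primary alcohol prevents relactonisation and gives O6 the most acid-labile ether in the molecule, which step 13 removes selectively.

Step 6
Reactants: 7 (3S)-N-methoxy-N-methyl-3-[3-(TBS-oxy)prop-1-en-2-yl]-4-(TES-oxy)butanamide
Product: 8 (3S)-3-[3-(TBS-oxy)prop-1-en-2-yl]-4-(TES-oxy)butanal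
Conditions: iBu2AlH, THF, −78 °C
Reagents that add atoms: none
Why: Hydride reduction of a Weinreb amide stops at the chelated tetrahedral aluminate, which releases the C9 aldehyde only on work-up.

Step 7
Reactants: 9 methyl 2,6-dimethoxybenzoate
Product: 10 methyl 2,6-dimethoxycyclohexa-2,5-diene-1-carboxylate
Conditions: K, NH3(l), THF, t-BuOH (1 equiv), −78 °C; then NH4Cl
Reagents that add atoms: none
Why: Birch reduction of a benzoate places hydrogen at the ipso and para carbons, giving a 1,4-dihydro ester in which C10 bears the future C14 as the ester and both future ring A carbonyls (C1, C5) are masked as methyl enol ethers.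

Step 8
Reactants: 10 methyl 2,6-dimethoxycyclohexa-2,5-diene-1-carboxylate; 8 (3S)-3-[3-(TBS-oxy)prop-1-en-2-yl]-4-(TES-oxy)butanal
Product: 11 methyl 1-[(3S)-1-hydroxy-3-[3-(TBS-oxy)prop-1-en-2-yl]-4-(TES-oxy)butyl]-2,6-dimethoxycyclohexa-2,5-diene-1-carboxylate (both C9 epimers)
Conditions: LiN(iPr)2, THF, −78 °C; then 8; AcOH quench at −78 °C
Reagents that add atoms: none
Why: Aldol addition of the lithium ester dienolate through its α-carbon (the site that also reacts in reductive alkylations of benzoates) makes the C9–C10 bond and the quaternary C10, the C9 epimer mixture being harmless because step 9 oxidises this centre and the cold quench forestalling retro-aldol.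

Step 9
Reactants: 11 methyl 1-[(3S)-1-hydroxy-3-[3-(TBS-oxy)prop-1-en-2-yl]-4-(TES-oxy)butyl]-2,6-dimethoxycyclohexa-2,5-diene-1-carboxylate
Product: 12 methyl 2,6-dimethoxy-1-[(3S)-3-[3-(TBS-oxy)prop-1-en-2-yl]-4-(TES-oxy)butanoyl]cyclohexa-2,5-diene-1-carboxylate
Conditions: Dess–Martin periodinane, pyridine, CH2Cl2, 0 °C to rt
Reagents that add atoms: none
Why: Dess–Martin oxidation of the hindered secondary alcohol under pyridine buffering spares the acid-sensitive enol ethers and silyl ethers and gives a β-keto ester that cannot enolise toward C10.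

Step 10
Reactants: 12 methyl 2,6-dimethoxy-1-[(3S)-3-[3-(TBS-oxy)prop-1-en-2-yl]-4-(TES-oxy)butanoyl]cyclohexa-2,5-diene-1-carboxylate
Product: 13 methyl 1-[(1S,3S)-1-hydroxy-3-[3-(TBS-oxy)prop-1-en-2-yl]-4-(TES-oxy)butyl]-2,6-dimethoxycyclohexa-2,5-diene-1-carboxylate
Conditions: (R)-2-methyl-CBS-oxazaborolidine (20 mol %), catecholborane, toluene, −78 °C
Reagents that add atoms: none
Why: Corey–Bakshi–Shibata reduction in which the quaternary C10 is the large and the C8 methylene the small ketone substituent, so the (R)-catalyst should deliver hydride to the face that gives the 9S alcohol, while catecholborane at this temperature leaves the enol ethers and the 1,1-disubstituted alkene alone.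

Step 11
Reactants: 13 methyl 1-[(1S,3S)-1-hydroxy-3-[3-(TBS-oxy)prop-1-en-2-yl]-4-(TES-oxy)butyl]-2,6-dimethoxycyclohexa-2,5-diene-1-carboxylate
Product: 14 (1S,3S)-1-[1-(hydroxymethyl)-2,6-dimethoxycyclohexa-2,5-dien-1-yl]-3-[3-(TBS-oxy)prop-1-en-2-yl]-4-(TES-oxy)butan-1-ol
Conditions: LiAlH4, THF, 0 °C to rt
Reagents that add atoms: none
Why: Hydride reduction of the ester turns the ester carbon into the C14 hydroxymethyl group while enol ethers, silyl ethers and the alkene are inert.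

Step 12
Reactants: 14 (1S,3S)-1-[1-(hydroxymethyl)-2,6-dimethoxycyclohexa-2,5-dien-1-yl]-3-[3-(TBS-oxy)prop-1-en-2-yl]-4-(TES-oxy)butan-1-ol
Product: 15 1-[(1S,3S)-1-(PMB-oxy)-3-[3-(TBS-oxy)prop-1-en-2-yl]-4-(TES-oxy)butyl]-1-[(PMB-oxy)methyl]-2,6-dimethoxycyclohexa-2,5-diene
Conditions: NaH, PMBCl, n-Bu4NI, DMF, 0 °C to rt
Reagents that add atoms: 4-methoxybenzyl chloride, COc1ccc(CCl)cc1
Why: Williamson etherification of both alkoxides protects O9 and O14 with one group that survives acid, base, samarium and palladium and is later removed oxidatively; with the ester gone there is no retro-aldol pathway for the C9 alkoxide.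

Step 13
Reactants: 15 1-[(1S,3S)-1-(PMB-oxy)-3-[3-(TBS-oxy)prop-1-en-2-yl]-4-(TES-oxy)butyl]-1-[(PMB-oxy)methyl]-2,6-dimethoxycyclohexa-2,5-diene
Product: 16 2-[(1S,3S)-4-hydroxy-1-(PMB-oxy)-3-[3-(TBS-oxy)prop-1-en-2-yl]butyl]-2-[(PMB-oxy)methyl]cyclohexane-1,3-dione
Conditions: AcOH/THF/H2O (1:2:1), rt
Reagents that add atoms: water, O
Why: Acid hydrolysis of the two methyl enol ethers (C-protonation, hydration of the oxocarbenium ion, loss of methanol) releases the 2,2-disubstituted 1,3-dione and the primary TES ether is solvolysed in the same operation, whereas the TBS and PMB ethers react far more slowly.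

Step 14
Reactants: 16 2-[(1S,3S)-4-hydroxy-1-(PMB-oxy)-3-[3-(TBS-oxy)prop-1-en-2-yl]butyl]-2-[(PMB-oxy)methyl]cyclohexane-1,3-dione
Product: 17 2-[(1S,3S)-4-iodo-1-(PMB-oxy)-3-[3-(TBS-oxy)prop-1-en-2-yl]butyl]-2-[(PMB-oxy)methyl]cyclohexane-1,3-dione
Conditions: I2, PPh3, imidazole, CH2Cl2, 0 °C
Reagents that add atoms: iodine, II
Why: Appel iodination converts the only free (primary) alcohol into the C6 iodide by displacement of the alkoxyphosphonium ion.

Step 15
Reactants: 17 2-[(1S,3S)-4-iodo-1-(PMB-oxy)-3-[3-(TBS-oxy)prop-1-en-2-yl]butyl]-2-[(PMB-oxy)methyl]cyclohexane-1,3-dione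
Product: 18 (3R)-3-hydroxy-2-[(1S,3S)-4-iodo-1-(PMB-oxy)-3-[3-(TBS-oxy)prop-1-en-2-yl]butyl]-2-[(PMB-oxy)methyl]cyclohexan-1-one (hydroxyl cis to the CH2OPMB arm)
Conditions: (S)-2-methyl-CBS-oxazaborolidine (20 mol %), catecholborane (1.1 equiv), CH2Cl2, −78 to −40 °C
Reagents that add atoms: none
Why: Group-selective Corey–Bakshi–Shibata reduction of a 2,2-disubstituted cyclohexane-1,3-dione: the (S)-catalyst (quaternary C10 as large substituent) allows only the R carbinol and hydride must also enter anti to the axial C14 arm (the branched C9 chain sits equatorial), demands that only one of the two carbonyls meets, so C1 (hydroxyl cis to C14) and the configuration of C10 are set together.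

Step 16
Reactants: 18 (3R)-3-hydroxy-2-[(1S,3S)-4-iodo-1-(PMB-oxy)-3-[3-(TBS-oxy)prop-1-en-2-yl]butyl]-2-[(PMB-oxy)methyl]cyclohexan-1-one
Product: 19 (3R)-3-acetoxy-2-[(1S,3S)-4-iodo-1-(PMB-oxy)-3-[3-(TBS-oxy)prop-1-en-2-yl]butyl]-2-[(PMB-oxy)methyl]cyclohexan-1-one
Conditions: Ac2O, DMAP, pyridine, rt
Reagents that add atoms: acetic anhydride, CC(=O)OC(C)=O
Why: Acylation protects the C1 hydroxyl, which would otherwise protonate the organosamarium of step 19, with a group orthogonal to every silyl and PMB ether.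

Step 17
Reactants: 19 (3R)-3-acetoxy-2-[(1S,3S)-4-iodo-1-(PMB-oxy)-3-[3-(TBS-oxy)prop-1-en-2-yl]butyl]-2-[(PMB-oxy)methyl]cyclohexan-1-one
Product: 21 (3R)-3-acetoxy-6-(hydroxymethyl)-2-[(1S,3S)-4-iodo-1-(PMB-oxy)-3-[3-(TBS-oxy)prop-1-en-2-yl]butyl]-2-[(PMB-oxy)methyl]cyclohexan-1-one (hydroxymethyl equatorial), via trimethylsilyl enol ether 20 (not isolated)
Conditions: Me3SiOTf, Et3N, CH2Cl2, 0 °C; then aq. HCHO, Yb(OTf)3 (10 mol %), THF, rt
Reagents that add atoms: formaldehyde, C=O; trimethylsilyl triflate (atoms in 20 only), C[Si](C)(C)OS(=O)(=O)C(F)(F)F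
Why: Soft enolisation can only go toward C4 because C10 is quaternary, and the silyl enol ether undergoes an aqueous Mukaiyama aldol reaction with formaldehyde that places C15 on C4, the configuration at C4 being of no consequence.

Step 18
Reactants: 21 (3R)-3-acetoxy-6-(hydroxymethyl)-2-[(1S,3S)-4-iodo-1-(PMB-oxy)-3-[3-(TBS-oxy)prop-1-en-2-yl]butyl]-2-[(PMB-oxy)methyl]cyclohexan-1-one
Product: 22 (3R)-3-acetoxy-2-[(1S,3S)-4-iodo-1-(PMB-oxy)-3-[3-(TBS-oxy)prop-1-en-2-yl]butyl]-2-[(PMB-oxy)methyl]-6-[(TIPS-oxy)methyl]cyclohexan-1-one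
Conditions: TIPSOTf, 2,6-lutidine, CH2Cl2, −78 °C
Reagents that add atoms: triisopropylsilyl triflate, CC(C)[Si](OS(=O)(=O)C(F)(F)F)(C(C)C)C(C)C
Why: Fast low-temperature silylation caps the β-hydroxy ketone before retro-aldol or dehydration and puts the most robust silyl group on O15.

Step 19
Reactants: 22 (3R)-3-acetoxy-2-[(1S,3S)-4-iodo-1-(PMB-oxy)-3-[3-(TBS-oxy)prop-1-en-2-yl]butyl]-2-[(PMB-oxy)methyl]-6-[(TIPS-oxy)methyl]cyclohexan-1-one
Product: 23 1β-acetoxy-9β,14-bis(PMB-oxy)-12-(TBS-oxy)-15-(TIPS-oxy)eudesm-11(13)-en-5α-ol (trans-decalin; 1R, 9S, H-7α, 4α-CH2OTIPS)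
Conditions: SmI2 (2.5 equiv), HMPA, THF, 0 °C; then NH4Cl
Reagents that add atoms: none
Why: Samarium Barbier cyclisation: SmI2 reduces the primary iodide to an alkylsamarium that adds to the only ketone through a six-membered chair with the C9 ether and the C7 side chain equatorial and the new C5–C6 bond equatorial on ring A (C14 stays axial), which should give the trans ring fusion with the axial 5α-hydroxyl.

Step 20
Reactants: 23 1β-acetoxy-9β,14-bis(PMB-oxy)-12-(TBS-oxy)-15-(TIPS-oxy)eudesm-11(13)-en-5α-ol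
Product: 24 9β,14-bis(PMB-oxy)-12-(TBS-oxy)-15-(TIPS-oxy)eudesm-11(13)-ene-1β,5α-diol
Conditions: iBu2AlH, CH2Cl2, −78 °C
Reagents that add atoms: none
Why: Reductive cleavage of the hindered acetate frees the equatorial C1 hydroxyl without touching the ethers, since no other reducible group is present.

Step 21
Reactants: 24 9β,14-bis(PMB-oxy)-12-(TBS-oxy)-15-(TIPS-oxy)eudesm-11(13)-ene-1β,5α-diol
Product: 25 1β-(methanesulfonyloxy)-9β,14-bis(PMB-oxy)-12-(TBS-oxy)-15-(TIPS-oxy)eudesm-11(13)-en-5α-ol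
Conditions: MsCl, Et3N, CH2Cl2, 0 °C
Reagents that add atoms: methanesulfonyl chloride, CS(=O)(=O)Cl
Why: Sulfonylation (through sulfene) takes the secondary equatorial C1 hydroxyl and leaves the tertiary C5 hydroxyl free, giving the 1,3-diol monosulfonate needed for fragmentation.

Step 22
Reactants: 25 1β-(methanesulfonyloxy)-9β,14-bis(PMB-oxy)-12-(TBS-oxy)-15-(TIPS-oxy)eudesm-11(13)-en-5α-ol
Product: 26 (1(10)E,7R,9S)-9,14-bis(PMB-oxy)-12-(TBS-oxy)-15-(TIPS-oxy)germacra-1(10),11(13)-dien-5-one (C4 as in 25)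
Conditions: KOtBu (1.3 equiv), t-BuOH/THF, 0 °C to rt, short reaction time
Reagents that add atoms: none
Why: KOtBu deprotonates the tertiary 5α-hydroxyl, and because the alkoxide C5–O bond, the C5–C10 bond and the equatorial C1–OMs bond are antiperiplanar in the chair–chair trans-decalin, C5–C10 and C1–O break in concert while C5=O and C1=C10 form. The closest known reaction type is the Wharton (Grob-type) fragmentation of decalin 1,3-diol monosulfonates to E-cyclodecenones. No ring is closed by bond formation, so no closure mode applies: the ten-membered ring arises because the bond shared by rings A and B is deleted. No stereocentre is created; C7 and C9 are untouched, and the alkene is E because C2 and C9 are anti about C1–C10 in 25, which leaves C14 cis to C2. The step needs fragmentation to win over elimination or substitution, and this is secured by the trans ring fusion and the equatorial mesylate, which has only ring C–C bonds anti to it so that E2 loss of methanesulfonic acid is stereoelectronically disfavoured. A small excess of base and a short reaction time limit enolisation of the product and loss of the β-silyloxy group.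

Step 23
Reactants: 26 (1(10)E,7R,9S)-9,14-bis(PMB-oxy)-12-(TBS-oxy)-15-(TIPS-oxy)germacra-1(10),11(13)-dien-5-one
Product: 27 (1(10)E,4E,7R,9S)-9,14-bis(PMB-oxy)-12-(TBS-oxy)-15-(TIPS-oxy)germacra-1(10),4,11(13)-trien-5-yl trifluoromethanesulfonate (C3 and C6 trans on the ring)
Conditions: KN(SiMe3)2, PhNTf2, THF, −78 °C
Reagents that add atoms: N-phenylbis(trifluoromethanesulfonimide), O=S(=O)(N(c1ccccc1)S(=O)(=O)C(F)(F)F)C(F)(F)F
Why: Enol triflate formation: deprotonation at C4 (activated by the β-silyloxy group, whereas C6 is flanked by the branched C7) and O-sulfonylation of the potassium enolate, the enolate arising from the conformer with C3 and C6 anti so that these ring carbons should end up trans on the new tetrasubstituted alkene.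

Step 24
Reactants: 27 (1(10)E,4E,7R,9S)-9,14-bis(PMB-oxy)-12-(TBS-oxy)-15-(TIPS-oxy)germacra-1(10),4,11(13)-trien-5-yl trifluoromethanesulfonate
Product: 28 (1(10)E,4Z,7S,9S)-9,14-bis(PMB-oxy)-12-(TBS-oxy)-15-(TIPS-oxy)germacra-1(10),4,11(13)-triene (C3 and C6 trans on the ring)
Conditions: Pd(OAc)2 (5 mol %), PPh3, HCO2H, n-Bu3N, DMF, 60 °C
Reagents that add atoms: none
Why: Palladium-catalysed formate reduction of an enol triflate (oxidative addition to zerovalent palladium, exchange of triflate for formate, loss of CO2, C–H reductive elimination) replaces the triflate by hydrogen with retention of alkene geometry, and allylic ethers are not ionised.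

Step 25
Reactants: 28 (1(10)E,4Z,7S,9S)-9,14-bis(PMB-oxy)-12-(TBS-oxy)-15-(TIPS-oxy)germacra-1(10),4,11(13)-triene
Product: 29 (1(10)E,4Z,7S,9S)-9,14-bis(PMB-oxy)-15-(TIPS-oxy)germacra-1(10),4,11(13)-trien-12-ol
Conditions: HF·pyridine, pyridine, THF, 0 °C
Reagents that add atoms: none
Why: Buffered fluoride cleaves the primary TBS ether much faster than the primary TIPS ether, so O12 alone is unmasked under conditions too mild for acid-induced transannular cyclisation.

Step 26
Reactants: 29 (1(10)E,4Z,7S,9S)-9,14-bis(PMB-oxy)-15-(TIPS-oxy)germacra-1(10),4,11(13)-trien-12-ol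
Product: 30 (1(10)E,4Z,7S,9S)-12-acetoxy-9,14-bis(PMB-oxy)-15-(TIPS-oxy)germacra-1(10),4,11(13)-triene
Conditions: Ac2O, Et3N, DMAP (cat.), CH2Cl2, 0 °C
Reagents that add atoms: acetic anhydride, CC(=O)OC(C)=O
Why: Acylation of the only free hydroxyl installs the C12 acetate of the target.

Step 27
Reactants: 30 (1(10)E,4Z,7S,9S)-12-acetoxy-9,14-bis(PMB-oxy)-15-(TIPS-oxy)germacra-1(10),4,11(13)-triene
Product: 31 (1(10)E,4Z,7S,9S)-12-acetoxy-15-(TIPS-oxy)germacra-1(10),4,11(13)-triene-9,14-diol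
Conditions: DDQ (2.5 equiv), CH2Cl2/pH 7 buffer, 0 °C
Reagents that add atoms: none
Why: Oxidative PMB cleavage (benzylic hydride abstraction, hydrolysis of the oxocarbenium ion) frees O9 and O14 under neutral conditions that the acetate, the TIPS ether and the diene tolerate.

Step 28
Reactants: 32 (R)-4-benzyl-3-propionyloxazolidin-2-one
Product: 33 (R)-4-benzyl-3-[(2R,3S)-3-hydroxy-2-methylbutanoyl]oxazolidin-2-one
Conditions: n-Bu2BOTf, iPr2NEt, CH2Cl2, −78 °C; acetaldehyde, −78 to 0 °C; H2O2, pH 7 buffer, MeOH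
Reagents that add atoms: acetaldehyde, CC=O
Why: Evans syn-aldol reaction: the Z boron enolate reacts through a chair transition state on the face away from the benzyl group, so the (R)-auxiliary should give the (2R,3S) syn adduct.

Step 29
Reactants: 33 (R)-4-benzyl-3-[(2R,3S)-3-hydroxy-2-methylbutanoyl]oxazolidin-2-one
Product: 34 (R)-4-benzyl-3-[(2R,3S)-3-(TBS-oxy)-2-methylbutanoyl]oxazolidin-2-one
Conditions: TBSOTf, 2,6-lutidine, CH2Cl2, 0 °C
Reagents that add atoms: tert-butyldimethylsilyl triflate, CC(C)(C)[Si](C)(C)OS(=O)(=O)C(F)(F)F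
Why: Silylation of the secondary alcohol prevents self-esterification of the hydroxy acid in step 31 and is removed together with the TIPS ether in step 33.

Step 30
Reactants: 34 (R)-4-benzyl-3-[(2R,3S)-3-(TBS-oxy)-2-methylbutanoyl]oxazolidin-2-one
Product: 36 (2R,3S)-3-(TBS-oxy)-2-methylbutanoic acid, via peroxy acid 35 (not isolated)
Conditions: LiOH, H2O2, THF/H2O, 0 °C; Na2SO3; then HCl to pH 3
Reagents that add atoms: hydrogen peroxide, OO
Why: Hydroperoxide attacks the exocyclic imide carbonyl selectively, and sulfite reduces the peroxy acid to the acid without epimerising C2.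

Step 31
Reactants: 31 (1(10)E,4Z,7S,9S)-12-acetoxy-15-(TIPS-oxy)germacra-1(10),4,11(13)-triene-9,14-diol; 36 (2R,3S)-3-(TBS-oxy)-2-methylbutanoic acid
Product: 37 (1(10)E,4Z,7S,9S)-12-acetoxy-14-[(2R,3S)-3-(TBS-oxy)-2-methylbutanoyloxy]-15-(TIPS-oxy)germacra-1(10),4,11(13)-trien-9-ol
Conditions: EDC·HCl, DMAP, CH2Cl2, −20 to 0 °C
Reagents that add atoms: none
Why: Steglich esterification in which the primary allylic C14 hydroxyl should react much faster than the hindered secondary C9 hydroxyl, a preference sharpened by the α-branched acid.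

Step 32
Reactants: 37 (1(10)E,4Z,7S,9S)-12-acetoxy-14-[(2R,3S)-3-(TBS-oxy)-2-methylbutanoyloxy]-15-(TIPS-oxy)germacra-1(10),4,11(13)-trien-9-ol
Product: 38 (1(10)E,4Z,7S,9S)-12-acetoxy-9-isobutyryloxy-14-[(2R,3S)-3-(TBS-oxy)-2-methylbutanoyloxy]-15-(TIPS-oxy)germacra-1(10),4,11(13)-triene
Conditions: (iPrCO)2O, Et3N, DMAP, CH2Cl2, rt
Reagents that add atoms: isobutyric anhydride, CC(C)C(=O)OC(=O)C(C)C
Why: DMAP-catalysed acylation of the remaining secondary allylic alcohol installs the C9 isobutyrate.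

Step 33
Reactants: 38 (1(10)E,4Z,7S,9S)-12-acetoxy-9-isobutyryloxy-14-[(2R,3S)-3-(TBS-oxy)-2-methylbutanoyloxy]-15-(TIPS-oxy)germacra-1(10),4,11(13)-triene
Product: 39 (1(10)E,4Z,7S,9S)-12-acetoxy-9-isobutyryloxy-14-[(2R,3S)-3-hydroxy-2-methylbutanoyloxy]germacra-1(10),4,11(13)-trien-15-ol
Conditions: HF·pyridine, pyridine, THF, 0 °C to rt
Reagents that add atoms: none
Why: Buffered fluoride removes both remaining silyl ethers without the basicity that would cause acyl migration or β-elimination in the hydroxy ester.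

Step 34
Reactants: 39 (1(10)E,4Z,7S,9S)-12-acetoxy-9-isobutyryloxy-14-[(2R,3S)-3-hydroxy-2-methylbutanoyloxy]germacra-1(10),4,11(13)-trien-15-ol
Product: 40 CNP0256542.1, (1(10)E,4S,5R,7R,9S)-12-acetoxy-4,5-epoxy-15-hydroxy-9-isobutyryloxy-14-[(2R,3S)-3-hydroxy-2-methylbutanoyloxy]germacra-1(10),11(13)-diene
Conditions: Ti(OiPr)4 (20 mol %), L-(+)-diethyl tartrate (25 mol %), t-BuOOH, 4 Å molecular sieves, CH2Cl2, −20 °C
Reagents that add atoms: tert-butyl hydroperoxide, CC(C)(C)OO
Why: Sharpless asymmetric epoxidation of the only free allylic alcohol: L-(+)-tartrate delivers oxygen to the face that turns a Z-type trisubstituted allylic alcohol such as nerol into its (2S,3R)-epoxide, here 4S,5R, which is also the exposed outer face of C4=C5 in the crossed ring conformation with C14 and C15 syn, so reagent and substrate control should agree.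

Compound list
1 | 2-bromoprop-2-en-1-ol | C=C(Br)CO | starting material
2 | tert-butyl[(2-bromoprop-2-en-1-yl)oxy]dimethylsilane | C=C(Br)CO[Si](C)(C)C(C)(C)C | intermediate
3 | 2-[3-(TBS-oxy)prop-1-en-2-yl]-4,4,5,5-tetramethyl-1,3,2-dioxaborolane | C=C(CO[Si](C)(C)C(C)(C)C)B1OC(C)(C)C(C)(C)O1 | intermediate
4 | furan-2(5H)-one | O=C1OCC=C1 | starting material
5 | (S)-4-[3-(TBS-oxy)prop-1-en-2-yl]dihydrofuran-2(3H)-one | C=C(CO[Si](C)(C)C(C)(C)C)[C@H]1COC(=O)C1 | intermediate
6 | (3S)-4-hydroxy-N-methoxy-N-methyl-3-[3-(TBS-oxy)prop-1-en-2-yl]butanamide | C=C(CO[Si](C)(C)C(C)(C)C)[C@@H](CO)CC(=O)N(C)OC | intermediate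
7 | (3S)-N-methoxy-N-methyl-3-[3-(TBS-oxy)prop-1-en-2-yl]-4-(TES-oxy)butanamide | C=C(CO[Si](C)(C)C(C)(C)C)[C@@H](CO[Si](CC)(CC)CC)CC(=O)N(C)OC | intermediate
8 | (3S)-3-[3-(TBS-oxy)prop-1-en-2-yl]-4-(TES-oxy)butanal | C=C(CO[Si](C)(C)C(C)(C)C)[C@@H](CO[Si](CC)(CC)CC)CC=O | intermediate
9 | methyl 2,6-dimethoxybenzoate | COC(=O)c1c(OC)cccc1OC | starting material
10 | methyl 2,6-dimethoxycyclohexa-2,5-diene-1-carboxylate | COC(=O)C1C(OC)=CCC=C1OC | intermediate
11 | aldol adduct, C9 alcohol as both epimers (7S) | C=C(CO[Si](C)(C)C(C)(C)C)[C@@H](CO[Si](CC)(CC)CC)CC(O)C1(C(=O)OC)C(OC)=CCC=C1OC | intermediate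
12 | C9 ketone (β-keto ester, 7S) | C=C(CO[Si](C)(C)C(C)(C)C)[C@@H](CO[Si](CC)(CC)CC)CC(=O)C1(C(=O)OC)C(OC)=CCC=C1OC | intermediate
13 | (7S,9S)-hydroxy ester | C=C(CO[Si](C)(C)C(C)(C)C)[C@@H](CO[Si](CC)(CC)CC)C[C@H](O)C1(C(=O)OC)C(OC)=CCC=C1OC | intermediate
14 | (7S,9S)-9,14-diol | C=C(CO[Si](C)(C)C(C)(C)C)[C@@H](CO[Si](CC)(CC)CC)C[C@H](O)C1(CO)C(OC)=CCC=C1OC | intermediate
15 | (7S,9S)-9,14-bis(PMB) ether, bis(enol ether) | C=C(CO[Si](C)(C)C(C)(C)C)[C@@H](CO[Si](CC)(CC)CC)C[C@H](OCc1ccc(OC)cc1)C1(COCc2ccc(OC)cc2)C(OC)=CCC=C1OC | intermediate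
16 | 2,2-disubstituted cyclohexane-1,3-dione with free C6 alcohol (7S,9S) | C=C(CO[Si](C)(C)C(C)(C)C)[C@@H](CO)C[C@H](OCc1ccc(OC)cc1)C1(COCc2ccc(OC)cc2)C(=O)CCCC1=O | intermediate
17 | dione C6 iodide (7S,9S) | C=C(CO[Si](C)(C)C(C)(C)C)[C@@H](CI)C[C@H](OCc1ccc(OC)cc1)C1(COCc2ccc(OC)cc2)C(=O)CCCC1=O | intermediate
18 | (1R)-C1 alcohol, hydroxyl cis to C14, C5 ketone | C=C(CO[Si](C)(C)C(C)(C)C)[C@@H](CI)C[C@H](OCc1ccc(OC)cc1)[C@@]1(COCc2ccc(OC)cc2)[C@H](O)CCCC1=O | intermediate
19 | C1 acetate of 18 | C=C(CO[Si](C)(C)C(C)(C)C)[C@@H](CI)C[C@H](OCc1ccc(OC)cc1)[C@@]1(COCc2ccc(OC)cc2)[C@H](OC(C)=O)CCCC1=O | intermediate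
20 | C4=C5 trimethylsilyl enol ether of 19 (not isolated) | C=C(CO[Si](C)(C)C(C)(C)C)[C@@H](CI)C[C@H](OCc1ccc(OC)cc1)[C@@]1(COCc2ccc(OC)cc2)[C@H](OC(C)=O)CCC=C1O[Si](C)(C)C | intermediate
21 | 4-(hydroxymethyl) ketone (C15 alcohol, equatorial) | C=C(CO[Si](C)(C)C(C)(C)C)[C@@H](CI)C[C@H](OCc1ccc(OC)cc1)[C@@]1(COCc2ccc(OC)cc2)[C@H](OC(C)=O)CC[C@@H](CO)C1=O | intermediate
22 | C15 TIPS ether of 21 | C=C(CO[Si](C)(C)C(C)(C)C)[C@@H](CI)C[C@H](OCc1ccc(OC)cc1)[C@@]1(COCc2ccc(OC)cc2)[C@H](OC(C)=O)CC[C@@H](CO[Si](C(C)C)(C(C)C)C(C)C)C1=O | intermediate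
23 | 1β-acetoxy-9β,14-bis(PMB-oxy)-12-(TBS-oxy)-15-(TIPS-oxy)eudesm-11(13)-en-5α-ol (trans-decalin) | C=C(CO[Si](C)(C)C(C)(C)C)[C@@H]1C[C@H](OCc2ccc(OC)cc2)[C@@]2(COCc3ccc(OC)cc3)[C@H](OC(C)=O)CC[C@@H](CO[Si](C(C)C)(C(C)C)C(C)C)[C@]2(O)C1 | intermediate
24 | 9β,14-bis(PMB-oxy)-12-(TBS-oxy)-15-(TIPS-oxy)eudesm-11(13)-ene-1β,5α-diol | C=C(CO[Si](C)(C)C(C)(C)C)[C@@H]1C[C@H](OCc2ccc(OC)cc2)[C@@]2(COCc3ccc(OC)cc3)[C@H](O)CC[C@@H](CO[Si](C(C)C)(C(C)C)C(C)C)[C@]2(O)C1 | intermediate
25 | 1β-(methanesulfonyloxy)-9β,14-bis(PMB-oxy)-12-(TBS-oxy)-15-(TIPS-oxy)eudesm-11(13)-en-5α-ol (key-step precursor) | C=C(CO[Si](C)(C)C(C)(C)C)[C@@H]1C[C@H](OCc2ccc(OC)cc2)[C@@]2(COCc3ccc(OC)cc3)[C@H](OS(C)(=O)=O)CC[C@@H](CO[Si](C(C)C)(C(C)C)C(C)C)[C@]2(O)C1 | intermediate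
26 | (1(10)E,7R,9S)-9,14-bis(PMB-oxy)-12-(TBS-oxy)-15-(TIPS-oxy)germacra-1(10),11(13)-dien-5-one (key-step product) | C=C(CO[Si](C)(C)C(C)(C)C)[C@@H]1C[C@H](OCc2ccc(OC)cc2)/C(COCc2ccc(OC)cc2)=C/CC[C@@H](CO[Si](C(C)C)(C(C)C)C(C)C)C(=O)C1 | intermediate
27 | (1(10)E,4E,7R,9S)-germacra-1(10),4,11(13)-trien-5-yl triflate | C=C(CO[Si](C)(C)C(C)(C)C)[C@@H]1C[C@H](OCc2ccc(OC)cc2)/C(COCc2ccc(OC)cc2)=C/CC/C(CO[Si](C(C)C)(C(C)C)C(C)C)=C(OS(=O)(=O)C(F)(F)F)/C1 | intermediate
28 | (1(10)E,4Z,7S,9S)-9,14-bis(PMB-oxy)-12-(TBS-oxy)-15-(TIPS-oxy)germacra-1(10),4,11(13)-triene | C=C(CO[Si](C)(C)C(C)(C)C)[C@@H]1C[C@H](OCc2ccc(OC)cc2)/C(COCc2ccc(OC)cc2)=C/CC/C(CO[Si](C(C)C)(C(C)C)C(C)C)=C/C1 | intermediate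
29 | C12 alcohol of 28 | C=C(CO)[C@@H]1C[C@H](OCc2ccc(OC)cc2)/C(COCc2ccc(OC)cc2)=C/CC/C(CO[Si](C(C)C)(C(C)C)C(C)C)=C/C1 | intermediate
30 | C12 acetate | C=C(COC(C)=O)[C@@H]1C[C@H](OCc2ccc(OC)cc2)/C(COCc2ccc(OC)cc2)=C/CC/C(CO[Si](C(C)C)(C(C)C)C(C)C)=C/C1 | intermediate
31 | (1(10)E,4Z,7S,9S)-12-acetoxy-15-(TIPS-oxy)germacra-1(10),4,11(13)-triene-9,14-diol | C=C(COC(C)=O)[C@@H]1C[C@H](O)/C(CO)=C/CC/C(CO[Si](C(C)C)(C(C)C)C(C)C)=C/C1 | intermediate
32 | (R)-4-benzyl-3-propionyloxazolidin-2-one | CCC(=O)N1[C@H](Cc2ccccc2)COC1=O | starting material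
33 | (R)-4-benzyl-3-[(2R,3S)-3-hydroxy-2-methylbutanoyl]oxazolidin-2-one | O=C(N1[C@H](Cc2ccccc2)COC1=O)[C@H](C)[C@H](C)O | intermediate
34 | (R)-4-benzyl-3-[(2R,3S)-3-(TBS-oxy)-2-methylbutanoyl]oxazolidin-2-one | O=C(N1[C@H](Cc2ccccc2)COC1=O)[C@H](C)[C@H](C)O[Si](C)(C)C(C)(C)C | intermediate
35 | (2R,3S)-3-(TBS-oxy)-2-methylbutaneperoxoic acid (not isolated) | OOC(=O)[C@H](C)[C@H](C)O[Si](C)(C)C(C)(C)C | intermediate
36 | (2R,3S)-3-(TBS-oxy)-2-methylbutanoic acid | OC(=O)[C@H](C)[C@H](C)O[Si](C)(C)C(C)(C)C | intermediate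
37 | C14 ester, C9 alcohol | C=C(COC(C)=O)[C@@H]1C[C@H](O)/C(COC(=O)[C@H](C)[C@H](C)O[Si](C)(C)C(C)(C)C)=C/CC/C(CO[Si](C(C)C)(C(C)C)C(C)C)=C/C1 | intermediate
38 | C9 isobutyrate, fully protected triester | C=C(COC(C)=O)[C@@H]1C[C@H](OC(=O)C(C)C)/C(COC(=O)[C@H](C)[C@H](C)O[Si](C)(C)C(C)(C)C)=C/CC/C(CO[Si](C(C)C)(C(C)C)C(C)C)=C/C1 | intermediate
39 | (1(10)E,4Z,7S,9S)-12-acetoxy-9-isobutyryloxy-14-[(2R,3S)-3-hydroxy-2-methylbutanoyloxy]germacra-1(10),4,11(13)-trien-15-ol | C=C(COC(C)=O)[C@@H]1C[C@H](OC(=O)C(C)C)/C(COC(=O)[C@H](C)[C@H](C)O)=C/CC/C(CO)=C/C1 | intermediate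
40 | CNP0256542.1 | C=C(COC(C)=O)[C@@H]1C[C@H](OC(=O)C(C)C)/C(COC(=O)[C@H](C)[C@H](C)O)=C/CC[C@@]2(CO)O[C@@H]2C1 | target

Total step count: 34. Longest linear sequence: 30 steps (steps 1–6, 8–27 and 31–34); step 7 and steps 28–30 are side branches.

Steps most likely to fail

1. Step 23 (enol triflate). The base may deprotonate on the C6 side instead of C4, the C4 enolate may form with the other alkene geometry, or it may expel the β-silyloxy group. The fallback sets out from 26 and separates regiocontrol from triflation. Silylation under equilibrating conditions (Me3SiCl, NaI, Et3N, MeCN, rt) should favour the tetrasubstituted (1(10)E,4E)-5-(trimethylsilyloxy)germacra-1(10),4,11(13)-triene F1. MeLi in THF at 0 °C then cleaves the O–Si bond to the regiodefined lithium enolate, which PhNTf2 traps as the enol triflate. The fallback comes back to the route at 27.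

2. Step 19 (samarium Barbier). The closure may give the cis ring junction, or the organosamarium may be protonated before it adds, leaving the reduced open-chain ketone. The fallback sets out from 22 and replaces the single-electron chemistry by a polar one: iodine–lithium exchange with t-BuLi (2.2 equiv, Et2O/pentane, −100 °C) followed by anionic 6-exo addition of the primary alkyllithium to the C5 ketone. It comes back at 23; any acetate cleaved on the way simply gives 24, the next compound. No new compound is made (F0).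

3. Step 8 (aldol at the quaternary carbon). The hindered, stabilised dienolate may add slowly, react through its γ-carbon, or the aldolate may revert on warming. The fallback sets out from 10 and 7 and makes the C9–C10 bond by Claisen-type acylation instead: the lithium enolate of 10 (LiN(iPr)2, THF, −78 to −40 °C) is acylated with Weinreb amide 7, whose chelated tetrahedral adduct cannot revert and collapses on work-up. It comes back at keto ester 12 and bypasses steps 6 and 9. No new compound is made (F0).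

Further compounds
F1 | step 23 | (1(10)E,4E,7R,9S)-9,14-bis(PMB-oxy)-12-(TBS-oxy)-15-(TIPS-oxy)-5-(trimethylsilyloxy)germacra-1(10),4,11(13)-triene | C=C(CO[Si](C)(C)C(C)(C)C)[C@@H]1C[C@H](OCc2ccc(OC)cc2)/C(COCc2ccc(OC)cc2)=C/CC/C(CO[Si](C(C)C)(C(C)C)C(C)C)=C(O[Si](C)(C)C)/C1
F0 | step 19 | none | none
F0 | step 8 | none | none
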